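The whole route rests on the homoallylic array C17=C8–C9–C10 of ring B. The exocyclic methylene and the quaternary fusion carbon C10, linked through C9, are the retron of a cyclopropylcarbinyl cation. In the key step a (bicyclo[3.1.0]hex-1-yl)methyl acetate ionises and its internal bond C8–C10 breaks. The cyclopentane C5–C6–C7–C8–C10 thereby grows into six-membered ring B, C8=C17 appears beside the C7 carbinol, and C10 is captured with inversion by a tethered enol ether, which closes ring A and sets the quaternary centre. The precursor, a cyclopropane-fused cyclopentanol carrying the intact nerol-derived side chain, comes from nerol by a Michael addition, two lactone alkylations and a diazo ketoester cyclopropanation.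

Key step: step 15

Remark on numbering: carbons are called by their labdane numbers C1–C20 in all intermediates, open-chain and bicyclic ones included; TBDPS = tert-butyl(diphenyl)silyl.
Remark on a reagent: 3-bromo-2-methoxyprop-1-ene (12) is taken as purchasable; otherwise it is made in one operation from 2-methoxypropene and N-bromosuccinimide.

Step 1
Reactants: 1 nerol, (2Z)-3,7-dimethylocta-2,6-dien-1-ol
Product: 2 tert-butyl{[(2Z)-3,7-dimethylocta-2,6-dien-1-yl]oxy}diphenylsilane
Conditions: t-BuPh2SiCl, imidazole, DMF, 0 °C → rt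
Reagents that add atoms: tert-butyl(chloro)diphenylsilane, CC(C)(C)[Si](Cl)(c1ccccc1)c1ccccc1
Why: Standard O-silylation of a primary allylic alcohol gives a silyl ether that should survive the bases, hydrides and Lewis acid used later; no stereocentre is formed.

Step 2
Reactants: 2 tert-butyl{[(2Z)-3,7-dimethylocta-2,6-dien-1-yl]oxy}diphenylsilane
Product: 4 (2E,6Z)-8-(TBDPS-oxy)-2,6-dimethylocta-2,6-dienal, via allylic alcohol 3 (not isolated)
Conditions: SeO2 (cat.), t-BuOOH, CH2Cl2, 0 °C → rt; then MnO2, CH2Cl2, rt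
Reagents that add atoms: tert-butyl hydroperoxide, CC(C)(C)OO (oxygen source, passed on through SeO2, O=[Se]=O)
Why: Riley-type SeO2 allylic oxidation (ene reaction, then [2,3]-shift) should attack the (E)-methyl group of the electron-richer terminal alkene, the alkene next to the silyloxy group being deactivated, and MnO2 completes the allylic oxidation to the (E)-enal, whose carbonyl carbon is C5.

Step 3
Reactants: 4 (2E,6Z)-8-(TBDPS-oxy)-2,6-dimethylocta-2,6-dienal; 5 (triphenylphosphoranylidene)acetaldehyde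
Product: 6 (2E,4E,8Z)-10-(TBDPS-oxy)-4,8-dimethyldeca-2,4,8-trienal
Conditions: toluene, 80 °C
Reagents that add atoms: none
Why: Wittig olefination with the stabilised formyl ylide should give the (E)-enal two carbons longer (C6 and C7), a slight deficit of ylide limiting a second homologation.

Step 4
Reactants: 7 S-tert-butyl ethanethioate
Product: 8 tert-butyl{[1-(tert-butylsulfanyl)ethenyl]oxy}dimethylsilane
Conditions: LiN(i-Pr)2, THF, −78 °C; then t-BuMe2SiCl, DMPU
Reagents that add atoms: tert-butyl(chloro)dimethylsilane, CC(C)(C)[Si](C)(C)Cl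
Why: Kinetic enolisation of the thioester and O-silylation give the silyl ketene thioacetal, the two-carbon nucleophile (C4 and C19) for the next step.

Step 5
Reactants: 6 (2E,4E,8Z)-10-(TBDPS-oxy)-4,8-dimethyldeca-2,4,8-trienal; 8 tert-butyl{[1-(tert-butylsulfanyl)ethenyl]oxy}dimethylsilane
Product: 9 S-tert-butyl (3S,4E,8Z)-10-(TBDPS-oxy)-4,8-dimethyl-3-(2-oxoethyl)deca-4,8-dienethioate
Conditions: (2R,5R)-5-benzyl-2-tert-butyl-3-methylimidazolidin-4-one·CCl3CO2H (20 mol %), H2O (2 equiv), CH2Cl2, −60 °C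
Reagents that add atoms: none
Why: In this iminium-catalysed Mukaiyama–Michael addition the (E)-iminium ion of 6 should be attacked at its β-carbon C5 (the δ-position C9 is screened by the C10 methyl group) on the Re face left open by the benzyl arm of the (2R,5R)-catalyst, which sets C5 (3S in 9).

Step 6
Reactants: 9 S-tert-butyl (3S,4E,8Z)-10-(TBDPS-oxy)-4,8-dimethyl-3-(2-oxoethyl)deca-4,8-dienethioate
Product: 11 (4S)-4-[(2E,6Z)-8-(TBDPS-oxy)-6-methylocta-2,6-dien-2-yl]oxan-2-one, via hydroxy thioester 10 (not isolated)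
Conditions: NaBH4, MeOH, −20 °C; then pyridinium p-toluenesulfonate (cat.), toluene, 80 °C
Reagents that add atoms: none
Why: Chemoselective borohydride reduction of the aldehyde beside the thioester, then acid-catalysed lactonisation (intramolecular transthioesterification driven by loss of volatile thiol), should give the δ-lactone whose only enolisable carbon is C4.

Step 7
Reactants: 11 (4S)-4-[(2E,6Z)-8-(TBDPS-oxy)-6-methylocta-2,6-dien-2-yl]oxan-2-one; 12 3-bromo-2-methoxyprop-1-ene
Product: 13 (3R,4S)-3-(2-methoxyprop-2-en-1-yl)-4-[(2E,6Z)-8-(TBDPS-oxy)-6-methylocta-2,6-dien-2-yl]oxan-2-one (3,4-trans)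
Conditions: LiN(i-Pr)2, THF, −78 °C; then 12, DMPU, −78 → −40 °C
Reagents that add atoms: none
Why: Lactone enolate alkylation with an allylic bromide brings in C1–C3 as a base-stable methyl enol ether (masked acetonyl group), trans to the C5 alkenyl group, a configuration that the next step erases.

Step 8
Reactants: 13 (3R,4S)-3-(2-methoxyprop-2-en-1-yl)-4-[(2E,6Z)-8-(TBDPS-oxy)-6-methylocta-2,6-dien-2-yl]oxan-2-one
Product: 14 (3S,4R)-3-(2-methoxyprop-2-en-1-yl)-3-methyl-4-[(2E,6Z)-8-(TBDPS-oxy)-6-methylocta-2,6-dien-2-yl]oxan-2-one (methyl trans to the alkenyl group)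
Conditions: LiN(i-Pr)2, THF, −78 °C; then MeI, DMPU, −78 → −30 °C
Reagents that add atoms: iodomethane, CI
Why: In this second enolate alkylation iodomethane should approach the tetrasubstituted lactone enolate anti to the adjacent C5 alkenyl group (1,2-induction in a six-membered enolate), so the quaternary centre C4 forms with the C18 methyl trans and the methoxyallyl arm cis to that group.

Step 9
Reactants: 14 (3S,4R)-3-(2-methoxyprop-2-en-1-yl)-3-methyl-4-[(2E,6Z)-8-(TBDPS-oxy)-6-methylocta-2,6-dien-2-yl]oxan-2-one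
Product: 15 (2S,3R)-2-(2-methoxyprop-2-en-1-yl)-2-methyl-3-[(2E,6Z)-8-(TBDPS-oxy)-6-methylocta-2,6-dien-2-yl]pentane-1,5-diol
Conditions: LiAlH4, THF, 0 °C
Reagents that add atoms: none
Why: Hydride reduction of the lactone gives the 1,5-diol with C19 at its final oxidation level; no stereocentre is touched.

Step 10
Reactants: 15 (2S,3R)-2-(2-methoxyprop-2-en-1-yl)-2-methyl-3-[(2E,6Z)-8-(TBDPS-oxy)-6-methylocta-2,6-dien-2-yl]pentane-1,5-diol
Product: 16 (4R,5S)-5-(2-methoxyprop-2-en-1-yl)-5-methyl-4-[(2E,6Z)-8-(TBDPS-oxy)-6-methylocta-2,6-dien-2-yl]oxan-2-one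
Conditions: Ag2CO3 on Celite, toluene, reflux
Reagents that add atoms: none
Why: Fétizon oxidation (oxidative lactonisation of a 1,5-diol) should start at the unhindered C7 hydroxyl and not at the neopentyl C19 hydroxyl, so the lactone carbonyl ends at C7 under neutral conditions that spare the enol ether.

Step 11
Reactants: 16 (4R,5S)-5-(2-methoxyprop-2-en-1-yl)-5-methyl-4-[(2E,6Z)-8-(TBDPS-oxy)-6-methylocta-2,6-dien-2-yl]oxan-2-one; 17 ethyl diazoacetate
Product: 19 ethyl (5R,6S)-7-(acetyloxy)-2-diazo-6-(2-methoxyprop-2-en-1-yl)-6-methyl-5-[(2E,6Z)-8-(TBDPS-oxy)-6-methylocta-2,6-dien-2-yl]-3-oxoheptanoate, via hydroxy diazo ketoester 18 (not isolated)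
Conditions: 17, LiN(i-Pr)2, THF, −78 °C; then 16, −78 °C; then Ac2O, −78 → 0 °C
Reagents that add atoms: acetic anhydride, CC(=O)OC(C)=O
Why: Acylation of lithiated ethyl diazoacetate by the lactone (ring-opening to the α-diazo-β-keto ester, which is too deactivated to add a second anion) joins C8 and C17 to C7, and the liberated C19 alkoxide is acetylated in the same flask so that it cannot insert into the carbenoid later.

Step 12
Reactants: 19 ethyl (5R,6S)-7-(acetyloxy)-2-diazo-6-(2-methoxyprop-2-en-1-yl)-6-methyl-5-[(2E,6Z)-8-(TBDPS-oxy)-6-methylocta-2,6-dien-2-yl]-3-oxoheptanoate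
Product: 20 ethyl (1R,4R,5R,6R)-4-[(2S)-1-(acetyloxy)-4-methoxy-2-methylpent-4-en-2-yl]-6-[(3Z)-5-(TBDPS-oxy)-3-methylpent-3-en-1-yl]-5-methyl-2-oxobicyclo[3.1.0]hexane-1-carboxylate
Conditions: Rh2(OAc)4 (1 mol %), CH2Cl2, rt, slow addition
Reagents that add atoms: none
Why: In this intramolecular cyclopropanation the rhodium carbenoid at C8 should add to the nearby C9=C10 alkene (five-membered tether, far faster than reaction with the remote enol ether); the E geometry places the C11 chain exo (trans to C5), and the reacting conformer keeps the bulky C4 group on the allylic centre C5 away from the forming ring, which sets C8, C9 and C10 anti to it.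

Step 13
Reactants: 20 ethyl (1R,4R,5R,6R)-4-[(2S)-1-(acetyloxy)-4-methoxy-2-methylpent-4-en-2-yl]-6-[(3Z)-5-(TBDPS-oxy)-3-methylpent-3-en-1-yl]-5-methyl-2-oxobicyclo[3.1.0]hexane-1-carboxylate
Product: 21 (1S,2R,4R,5R,6R)-6-[(3Z)-5-(TBDPS-oxy)-3-methylpent-3-en-1-yl]-4-[(2S)-1-hydroxy-4-methoxy-2-methylpent-4-en-2-yl]-1-(hydroxymethyl)-5-methylbicyclo[3.1.0]hexan-2-ol
Conditions: LiAlH4, THF, −78 → 0 °C
Reagents that add atoms: none
Why: Hydride reduction of ketone, ethyl ester and acetate in one operation; hydride should reach C7 from the face opposite the cyclopropane, whose endo C9–H blocks the other face, giving the carbinol cis to the cyclopropane (7R, the later 7α-hydroxyl).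

Step 14
Reactants: 21 (1S,2R,4R,5R,6R)-6-[(3Z)-5-(TBDPS-oxy)-3-methylpent-3-en-1-yl]-4-[(2S)-1-hydroxy-4-methoxy-2-methylpent-4-en-2-yl]-1-(hydroxymethyl)-5-methylbicyclo[3.1.0]hexan-2-ol
Product: 22 {(1S,2R,4R,5R,6R)-4-[(2S)-1-(acetyloxy)-4-methoxy-2-methylpent-4-en-2-yl]-6-[(3Z)-5-(TBDPS-oxy)-3-methylpent-3-en-1-yl]-2-hydroxy-5-methylbicyclo[3.1.0]hexan-1-yl}methyl acetate
Conditions: Ac2O (2.1 equiv), Et3N, DMAP (5 mol %), CH2Cl2, −40 °C
Reagents that add atoms: acetic anhydride, CC(=O)OC(C)=O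
Why: Sterically controlled acylation should acetylate the two primary hydroxyls (C17 and C19) and leave the secondary C7 hydroxyl, which is flanked by quaternary C8 on the cyclopropane face; the C19 acetate is the one kept in the target and the C17 acetate is the leaving group of the key step.

Step 15
Reactants: 22 {(1S,2R,4R,5R,6R)-4-[(2S)-1-(acetyloxy)-4-methoxy-2-methylpent-4-en-2-yl]-6-[(3Z)-5-(TBDPS-oxy)-3-methylpent-3-en-1-yl]-2-hydroxy-5-methylbicyclo[3.1.0]hexan-1-yl}methyl acetate
Product: 25 (4S,5R,7R,9R,10S)-19-acetoxy-7α-hydroxy-15-(TBDPS-oxy)labda-8(17),13Z-dien-2-one, via C7 trimethylsilyl ether 23 (not isolated), via cyclised oxocarbenium triflate 24 (not isolated)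
Conditions: Me3SiOSO2CF3 (2.5 equiv), 2,6-di-tert-butyl-4-methylpyridine (3 equiv), CH2Cl2, −78 → −20 °C; then 0.5 M HCl, THF, 0 °C
Reagents that add atoms: water, O (oxygen of the C2 carbonyl on hydrolysis)
Why: Proposed new method: the silyl triflate first silylates the C7 hydroxyl and then ionises the primary cyclopropylcarbinyl acetate at C17 (the neopentyl C19 acetate cannot ionise); the bisected cyclopropylcarbinyl cation opens at the internal bond C8–C10 because C10 is the only fully substituted cyclopropane carbon, which turns the cyclopentane C5–C6–C7–C8–C10 into six-membered ring B with C9 inserted and leaves C8=C17 as the exocyclic methylene. The positive charge developing at C10 is captured on the side anti to the breaking C8–C10 bond by C1 of the tethered methyl enol ether, a 6-(enolendo)-exo-tet closure of ring A through a chair that carries C19 and C20 axial, and acid work-up hydrolyses the oxocarbenium ion to the C2 ketone and removes the trimethylsilyl group. C10 is the only new stereocentre and is set by this inversion; because the C5 side chain stands anti to the cyclopropane in 22, the result is the trans-fused decalin with the C20 methyl β, while C4, C5, C7 and C9 are carried through unchanged. The closest known reaction types are the cyclopropylcarbinyl–homoallyl rearrangement with nucleophilic capture (Julia olefin synthesis), stereoinvertive substitution at quaternary carbons of cyclopropylcarbinyl derivatives by heteroatom nucleophiles, and cation–olefin cyclisations initiated by acylcyclopropanes; new is a tethered carbon nucleophile acting on the internal bond of a bicyclo[3.1.0]hexane, so that substitution, ring expansion and ring closure coincide. The step needs cleavage of C8–C10 rather than C8–C9 (secured by the C20 methyl on C10 and the six-membered reach of the tether) and C–C capture ahead of proton loss or capture by the much less nucleophilic C13=C14 alkene (secured by the high nucleophilicity of the enol ether and the hindered, non-nucleophilic base).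

Step 16
Reactants: 25 (4S,5R,7R,9R,10S)-19-acetoxy-7α-hydroxy-15-(TBDPS-oxy)labda-8(17),13Z-dien-2-one
Product: 26 (2R,4S,5R,7R,9R,10S)-19-acetoxy-15-(TBDPS-oxy)labda-8(17),13Z-diene-2α,7α-diol
Conditions: SmI2 (2.5 equiv), H2O, Et3N, THF, −20 °C
Reagents that add atoms: none
Why: Single-electron reduction with SmI2 passes through a ketyl and an α-oxy organosamarium that should be protonated under thermodynamic control, so the C2–O bond ends equatorial (2α) away from the syn-axial C20 methyl and C19 acetoxymethyl groups that would steer hydride reagents to the axial alcohol; with limited reagent at low temperature the acetate and alkenes should remain.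

Step 17
Reactants: 26 (2R,4S,5R,7R,9R,10S)-19-acetoxy-15-(TBDPS-oxy)labda-8(17),13Z-diene-2α,7α-diol
Product: 27 (2R,4S,5R,7R,9R,10S)-2α,7α,15-trihydroxylabda-8(17),13Z-dien-19-yl acetate (CNP0174017.2)
Conditions: n-Bu4NF, AcOH, THF, 0 °C → rt
Reagents that add atoms: none
Why: Fluoride-mediated desilylation, buffered with acetic acid so that the C19 acetate neither cleaves nor migrates, frees the C15 hydroxyl and gives the target.

Compound list
1 | nerol, (2Z)-3,7-dimethylocta-2,6-dien-1-ol | CC(C)=CCC/C(C)=C\CO | starting material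
2 | tert-butyl{[(2Z)-3,7-dimethylocta-2,6-dien-1-yl]oxy}diphenylsilane | CC(C)=CCC/C(C)=C\CO[Si](c1ccccc1)(c1ccccc1)C(C)(C)C | intermediate
3 | (2E,6Z)-8-(TBDPS-oxy)-2,6-dimethylocta-2,6-dien-1-ol | OC/C(C)=C/CC/C(C)=C\CO[Si](c1ccccc1)(c1ccccc1)C(C)(C)C | intermediate (not isolated)
4 | (2E,6Z)-8-(TBDPS-oxy)-2,6-dimethylocta-2,6-dienal | O=C/C(C)=C/CC/C(C)=C\CO[Si](c1ccccc1)(c1ccccc1)C(C)(C)C | intermediate
5 | (triphenylphosphoranylidene)acetaldehyde | O=CC=P(c1ccccc1)(c1ccccc1)c1ccccc1 | starting material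
6 | (2E,4E,8Z)-10-(TBDPS-oxy)-4,8-dimethyldeca-2,4,8-trienal | O=C/C=C/C(C)=C/CC/C(C)=C\CO[Si](c1ccccc1)(c1ccccc1)C(C)(C)C | intermediate
7 | S-tert-butyl ethanethioate | CC(=O)SC(C)(C)C | starting material
8 | tert-butyl{[1-(tert-butylsulfanyl)ethenyl]oxy}dimethylsilane | C=C(O[Si](C)(C)C(C)(C)C)SC(C)(C)C | intermediate
9 | S-tert-butyl (3S,4E,8Z)-10-(TBDPS-oxy)-4,8-dimethyl-3-(2-oxoethyl)deca-4,8-dienethioate | O=CC[C@H](/C(C)=C/CC/C(C)=C\CO[Si](c1ccccc1)(c1ccccc1)C(C)(C)C)CC(=O)SC(C)(C)C | intermediate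
10 | S-tert-butyl (3S,4E,8Z)-10-(TBDPS-oxy)-3-(2-hydroxyethyl)-4,8-dimethyldeca-4,8-dienethioate | OCC[C@H](/C(C)=C/CC/C(C)=C\CO[Si](c1ccccc1)(c1ccccc1)C(C)(C)C)CC(=O)SC(C)(C)C | intermediate (not isolated)
11 | (4S)-4-[(2E,6Z)-8-(TBDPS-oxy)-6-methylocta-2,6-dien-2-yl]oxan-2-one | O=C1OCC[C@H](/C(C)=C/CC/C(C)=C\CO[Si](c2ccccc2)(c2ccccc2)C(C)(C)C)C1 | intermediate
12 | 3-bromo-2-methoxyprop-1-ene | C=C(OC)CBr | starting material
13 | (3R,4S)-3-(2-methoxyprop-2-en-1-yl)-4-[(2E,6Z)-8-(TBDPS-oxy)-6-methylocta-2,6-dien-2-yl]oxan-2-one | O=C1OCC[C@H](/C(C)=C/CC/C(C)=C\CO[Si](c2ccccc2)(c2ccccc2)C(C)(C)C)[C@H]1CC(OC)=C | intermediate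
14 | (3S,4R)-3-(2-methoxyprop-2-en-1-yl)-3-methyl-4-[(2E,6Z)-8-(TBDPS-oxy)-6-methylocta-2,6-dien-2-yl]oxan-2-one | O=C1OCC[C@H](/C(C)=C/CC/C(C)=C\CO[Si](c2ccccc2)(c2ccccc2)C(C)(C)C)[C@]1(C)CC(OC)=C | intermediate
15 | (2S,3R)-2-(2-methoxyprop-2-en-1-yl)-2-methyl-3-[(2E,6Z)-8-(TBDPS-oxy)-6-methylocta-2,6-dien-2-yl]pentane-1,5-diol | OCC[C@H](/C(C)=C/CC/C(C)=C\CO[Si](c1ccccc1)(c1ccccc1)C(C)(C)C)[C@](C)(CC(OC)=C)CO | intermediate
16 | (4R,5S)-5-(2-methoxyprop-2-en-1-yl)-5-methyl-4-[(2E,6Z)-8-(TBDPS-oxy)-6-methylocta-2,6-dien-2-yl]oxan-2-one | O=C1C[C@H](/C(C)=C/CC/C(C)=C\CO[Si](c2ccccc2)(c2ccccc2)C(C)(C)C)[C@](C)(CC(OC)=C)CO1 | intermediate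
17 | ethyl diazoacetate | CCOC(=O)C=[N+]=[N-] | starting material
18 | ethyl (5R,6S)-2-diazo-7-hydroxy-6-(2-methoxyprop-2-en-1-yl)-6-methyl-5-[(2E,6Z)-8-(TBDPS-oxy)-6-methylocta-2,6-dien-2-yl]-3-oxoheptanoate (formed as its lithium alkoxide) | C=C(OC)C[C@](C)(CO)[C@H](CC(=O)C(=[N+]=[N-])C(=O)OCC)/C(C)=C/CC/C(C)=C\CO[Si](c1ccccc1)(c1ccccc1)C(C)(C)C | intermediate (not isolated)
19 | ethyl (5R,6S)-7-(acetyloxy)-2-diazo-6-(2-methoxyprop-2-en-1-yl)-6-methyl-5-[(2E,6Z)-8-(TBDPS-oxy)-6-methylocta-2,6-dien-2-yl]-3-oxoheptanoate | C=C(OC)C[C@](C)(COC(C)=O)[C@H](CC(=O)C(=[N+]=[N-])C(=O)OCC)/C(C)=C/CC/C(C)=C\CO[Si](c1ccccc1)(c1ccccc1)C(C)(C)C | intermediate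
20 | ethyl (1R,4R,5R,6R)-4-[(2S)-1-(acetyloxy)-4-methoxy-2-methylpent-4-en-2-yl]-6-[(3Z)-5-(TBDPS-oxy)-3-methylpent-3-en-1-yl]-5-methyl-2-oxobicyclo[3.1.0]hexane-1-carboxylate | C=C(OC)C[C@](C)(COC(C)=O)[C@@H]1CC(=O)[C@@]2(C(=O)OCC)[C@H](CC/C(C)=C\CO[Si](c3ccccc3)(c3ccccc3)C(C)(C)C)[C@@]12C | intermediate
21 | (1S,2R,4R,5R,6R)-6-[(3Z)-5-(TBDPS-oxy)-3-methylpent-3-en-1-yl]-4-[(2S)-1-hydroxy-4-methoxy-2-methylpent-4-en-2-yl]-1-(hydroxymethyl)-5-methylbicyclo[3.1.0]hexan-2-ol | C=C(OC)C[C@](C)(CO)[C@@H]1C[C@@H](O)[C@@]2(CO)[C@H](CC/C(C)=C\CO[Si](c3ccccc3)(c3ccccc3)C(C)(C)C)[C@@]12C | intermediate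
22 | {(1S,2R,4R,5R,6R)-4-[(2S)-1-(acetyloxy)-4-methoxy-2-methylpent-4-en-2-yl]-6-[(3Z)-5-(TBDPS-oxy)-3-methylpent-3-en-1-yl]-2-hydroxy-5-methylbicyclo[3.1.0]hexan-1-yl}methyl acetate | C=C(OC)C[C@](C)(COC(C)=O)[C@@H]1C[C@@H](O)[C@@]2(COC(C)=O)[C@H](CC/C(C)=C\CO[Si](c3ccccc3)(c3ccccc3)C(C)(C)C)[C@@]12C | intermediate
23 | C7 trimethylsilyl ether of 22 | C=C(OC)C[C@](C)(COC(C)=O)[C@@H]1C[C@@H](O[Si](C)(C)C)[C@@]2(COC(C)=O)[C@H](CC/C(C)=C\CO[Si](c3ccccc3)(c3ccccc3)C(C)(C)C)[C@@]12C | intermediate (not isolated)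
24 | cyclised 2-methoxy oxocarbenium triflate: 19-acetoxy-7α-(trimethylsilyloxy)-15-(TBDPS-oxy)labda-8(17),13Z-diene with C2=O(+)–CH3 | C=C1[C@H](O[Si](C)(C)C)C[C@H]2[C@@](C)(COC(C)=O)CC(=[O+]C)C[C@]2(C)[C@H]1CC/C(C)=C\CO[Si](c3ccccc3)(c3ccccc3)C(C)(C)C.[O-]S(=O)(=O)C(F)(F)F | intermediate (not isolated)
25 | (4S,5R,7R,9R,10S)-19-acetoxy-7α-hydroxy-15-(TBDPS-oxy)labda-8(17),13Z-dien-2-one | C=C1[C@H](O)C[C@H]2[C@@](C)(COC(C)=O)CC(=O)C[C@]2(C)[C@H]1CC/C(C)=C\CO[Si](c3ccccc3)(c3ccccc3)C(C)(C)C | intermediate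
26 | (2R,4S,5R,7R,9R,10S)-19-acetoxy-15-(TBDPS-oxy)labda-8(17),13Z-diene-2α,7α-diol | C=C1[C@H](O)C[C@H]2[C@@](C)(COC(C)=O)C[C@H](O)C[C@]2(C)[C@H]1CC/C(C)=C\CO[Si](c3ccccc3)(c3ccccc3)C(C)(C)C | intermediate
27 | (2R,4S,5R,7R,9R,10S)-2α,7α,15-trihydroxylabda-8(17),13Z-dien-19-yl acetate (CNP0174017.2) | C=C1[C@H](O)C[C@H]2[C@@](C)(COC(C)=O)C[C@H](O)C[C@]2(C)[C@H]1CC/C(C)=C\CO | target

Total step count: 17. Longest linear sequence: 16 steps (steps 1–3 and 5–17 from nerol; step 4 prepares reagent 8).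

Steps most likely to fail

Step 15 (Proposed new method). After ionisation the cation may lose a proton, be captured by acetate, or open at the external C8–C9 bond instead of being captured by C1; the enol ether may also be lost to adventitious acid before ionisation. The fallback separates the events into two known operations and sets out from 22. MgBr2·OEt2 in CH2Cl2 should convert the cyclopropylcarbinyl acetate into the ring-expanded homoallylic tertiary bromide (1R,3S,4S,5S)-4-bromo-5-[(2S)-1-(acetyloxy)-4-methoxy-2-methylpent-4-en-2-yl]-3-[(3Z)-5-(TBDPS-oxy)-3-methylpent-3-en-1-yl]-4-methyl-2-methylidenecyclohexan-1-ol F1. This is the cyclopropylcarbinyl–homoallyl rearrangement with halide capture at the more substituted carbon, and ring B is again made by cleavage of the C8–C10 bond. AgOSO2CF3 with 2,6-di-tert-butyl-4-methylpyridine at −78 °C should then ionise the bromide and let the enol ether alkylate C10 (Lewis-acid α-tert-alkylation of an enol ether), closing ring A through the chair with the C20 methyl axial. Dilute acid work-up returns the route to 25.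

Step 13. Hydride may add to C7 from the cyclopropane face or without facial selectivity, which would end as the 7β-alcohol. The fallback replaces substrate control by reagent control and sets out from 20. Corey–Bakshi–Shibata reduction ((S)-2-methyl-CBS-oxazaborolidine, catecholborane, toluene, −78 °C; C8 as the large and C6 as the small group) should give ethyl (1R,2R,4R,5R,6R)-4-[(2S)-1-(acetyloxy)-4-methoxy-2-methylpent-4-en-2-yl]-6-[(3Z)-5-(TBDPS-oxy)-3-methylpent-3-en-1-yl]-2-hydroxy-5-methylbicyclo[3.1.0]hexane-1-carboxylate F2 without touching esters or alkenes. LiAlH4 then reduces the ester and cleaves the acetate, which returns the route to 21.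

Step 16. The ketyl may be protonated under kinetic control, giving the axial 2β-alcohol, or the acetate may be over-reduced. The fallback sets out from 25. Desilylation first (n-Bu4NF, AcOH, THF) gives 19-acetoxy-7α,15-dihydroxylabda-8(17),13Z-dien-2-one F3. Enzymatic reduction with an NADPH-dependent ketoreductase (alcohol dehydrogenase class; glucose and glucose dehydrogenase for cofactor recycling; aqueous buffer with DMSO), chosen from a panel for hydride delivery to the β-face of C2, then gives 27 directly. The enzyme overrides the substrate bias that sends small hydride reagents to the α-face.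

Further compounds
F1 | step 15 | (1R,3S,4S,5S)-4-bromo-5-[(2S)-1-(acetyloxy)-4-methoxy-2-methylpent-4-en-2-yl]-3-[(3Z)-5-(TBDPS-oxy)-3-methylpent-3-en-1-yl]-4-methyl-2-methylidenecyclohexan-1-ol | C=C1[C@H](O)C[C@@H]([C@](C)(CC(OC)=C)COC(C)=O)[C@](C)(Br)[C@H]1CC/C(C)=C\CO[Si](c2ccccc2)(c2ccccc2)C(C)(C)C
F2 | step 13 | ethyl (1R,2R,4R,5R,6R)-4-[(2S)-1-(acetyloxy)-4-methoxy-2-methylpent-4-en-2-yl]-6-[(3Z)-5-(TBDPS-oxy)-3-methylpent-3-en-1-yl]-2-hydroxy-5-methylbicyclo[3.1.0]hexane-1-carboxylate | C=C(OC)C[C@](C)(COC(C)=O)[C@@H]1C[C@@H](O)[C@@]2(C(=O)OCC)[C@H](CC/C(C)=C\CO[Si](c3ccccc3)(c3ccccc3)C(C)(C)C)[C@@]12C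
F3 | step 16 | (4S,5R,7R,9R,10S)-19-acetoxy-7α,15-dihydroxylabda-8(17),13Z-dien-2-one | C=C1[C@H](O)C[C@H]2[C@@](C)(COC(C)=O)CC(=O)C[C@]2(C)[C@H]1CC/C(C)=C\CO
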